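**Retrosynthetic overview**
1. The last bond made is the ether C3–O. Acid frees the C6 alcohol, which adds to the ring A enone (5-exo oxa-Michael). This closes the oxolane bridge and fixes C3.
2. Before that, the acrylic acid comes from a C13 acetyl group (enol triflate, hydroxycarbonylation). Ring C comes from an intramolecular Michael addition (C13 to C14) onto an α-methylene δ-lactone.
3. Ring B (δ-lactone) comes from the acyl C–O bond C20–O–C7, formed after selective reduction of a C20 aldehyde.
4. The crowded C9–C10 bond is relayed from a C–O bond. A ring A hydroxymethylene ketone is O-allylated by a Baylis–Hillman bromide, and a Claisen rearrangement then sets C10 and C9.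
5. Ring A is bought as 4,4-dimethylcyclohexenone. C5 comes from a new copper-catalysed desymmetrising tert-butoxymethyl transfer to the derived dienone. Ring order: A, B, C, ether bridge.

**Atom labels (ent-kaurane style)**
- C1 ketone; C2/C3 enone carbons (C3 becomes the ether CH); C4 CMe2; C5 CH bearing C6H2O.
- C10 spiro carbon; C20 lactone OCH2; C7 lactone C=O; C8/C9 ring-fusion CH.
- C11, C12, C14 ring C CH2; C13 CH bearing C16(=C17H2)C15O2H.

**Assumption:** the sense of induction of the phosphoramidite in step 2 is taken by analogy with diethylzinc additions. Both ligand antipodes are sold, so (S)-4 is reachable either way.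

**Step 1**
Reactants: 1 4,4-dimethylcyclohex-2-en-1-one
Product: 2 4,4-dimethylcyclohexa-2,5-dien-1-one
Conditions: DDQ, dioxane, reflux
Reagents that add atoms: none
Why: DDQ dehydrogenation (hydride abstraction from the enol, then proton loss) must stop at the cross-conjugated dienone because C4 is quaternary, and no stereocentre is formed.

**Step 2**
Reactants: 2 4,4-dimethylcyclohexa-2,5-dien-1-one
Product: 4 (S)-5-(tert-butoxymethyl)-4,4-dimethylcyclohex-2-en-1-one, via zinc enolate 3 (not isolated)
Conditions: t-BuOMe, s-BuLi, KOt-Bu, −78 °C; ZnBr2, −78 to 0 °C, salts settled; then 2, Cu(OTf)2 (2 mol%), phosphoramidite from (R)-BINOL and bis[(S)-1-phenylethyl]amine (4 mol%), PhMe, −30 °C; 1 M HCl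
Reagents that add atoms: tert-butyl methyl ether, COC(C)(C)C
Why: Proposed new method: enantioselective copper/phosphoramidite-catalysed conjugate transfer of a tert-butoxymethyl group (a protected hydroxymethyl anion) from bis(tert-butoxymethyl)zinc, in which zinc-to-copper transmetalation gives a chiral Cu–CH2Ot-Bu species (no β-hydrogen, poor α-leaving group) that binds one of the two enantiotopic enone faces and delivers C6 to C5 to set 5S, while the resulting zinc enolate blocks a second addition; the closest known reaction types are Feringa-type asymmetric conjugate additions of dialkylzincs to 4,4-disubstituted cyclohexenones and cyclohexadienones, and stoichiometric racemic tert-butoxymethyl cuprate additions to enones.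

**Step 3**
Reactants: 4 (S)-5-(tert-butoxymethyl)-4,4-dimethylcyclohex-2-en-1-one
Product: 5 (5R,6Z)-5-(tert-butoxymethyl)-6-(hydroxymethylidene)-4,4-dimethylcyclohex-2-en-1-one
Conditions: NaH, HCO2Et, cat. EtOH, THF, 0 to 23 °C; 1 M HCl
Reagents that add atoms: ethyl formate, CCOC=O
Why: In this crossed Claisen condensation (α-formylation) C10 is the only enolisable carbon (C2 is vinylic, C4 quaternary), the product is drained as its stabilised enolate, and C5 keeps its geometry (only the CIP descriptor changes).

**Step 4**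
Reactants: 6 1-methylcyclopentene
Product: 8 5-oxohexanal, via ozonide 7 (not isolated)
Conditions: O3, CH2Cl2, −78 °C; Me2S, −78 to 23 °C
Reagents that add atoms: ozone, [O-][O+]=O
Why: Ozonolysis with reductive work-up (Criegee mechanism) cleaves the only alkene cleanly to the keto aldehyde.

**Step 5**
Reactants: 8 5-oxohexanal; 9 methyl acrylate
Product: 10 methyl 3-hydroxy-2-methylidene-7-oxooctanoate (racemic)
Conditions: DABCO (0.5 equiv), dioxane/H2O 1:1, 23 °C
Reagents that add atoms: none
Why: In the Morita–Baylis–Hillman reaction the aldehyde is far more electrophilic than the methyl ketone, and the racemic carbinol centre is erased in step 6.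

**Step 6**
Reactants: 10 methyl 3-hydroxy-2-methylidene-7-oxooctanoate
Product: 11 methyl (Z)-2-(bromomethyl)-7-oxooct-2-enoate
Conditions: PBr3 (0.4 equiv), Et2O, 0 °C
Reagents that add atoms: phosphorus tribromide, BrP(Br)Br
Why: SN2′ bromination of a Baylis–Hillman alcohol gives the conjugated trisubstituted bromide, reliably as the Z isomer with the alkyl chain cis to CH2Br.

**Step 7**
Reactants: 5 (5R,6Z)-5-(tert-butoxymethyl)-6-(hydroxymethylidene)-4,4-dimethylcyclohex-2-en-1-one; 11 methyl (Z)-2-(bromomethyl)-7-oxooct-2-enoate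
Product: 13 methyl (3S)-3-[(1S,6R)-6-(tert-butoxymethyl)-1-formyl-5,5-dimethyl-2-oxocyclohex-3-en-1-yl]-2-methylidene-7-oxooctanoate, via allyl vinyl ether 12 (not isolated)
Conditions: K2CO3, DMF, 23 °C; filter, dilute with PhMe, 130 °C, sealed tube
Reagents that add atoms: none
Why: Williamson-type O-alkylation (the hindered C10 cannot compete with the exposed enol oxygen) gives the (E)-enol ether, and the Claisen rearrangement through a chair on the ring A face opposite the pseudo-axial CH2Ot-Bu group then sets C10 (C9 trans to C6, C20 cis to C6) and C9 (C11 anti to C5, H9 under ring A) while leaving the C8=C14 methylene ester.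

**Step 8**
Reactants: 13 methyl (3S)-3-[(1S,6R)-6-(tert-butoxymethyl)-1-formyl-5,5-dimethyl-2-oxocyclohex-3-en-1-yl]-2-methylidene-7-oxooctanoate
Product: 15 (5S,6S,11R)-11-(tert-butoxymethyl)-10,10-dimethyl-4-methylidene-5-(4-oxopentyl)-2-oxaspiro[5.5]undec-8-ene-3,7-dione, via hydroxy ester 14 (not isolated)
Conditions: NaBH4, CH2Cl2/MeOH 1:1, −78 °C; then CSA (10 mol%), CH2Cl2, 23 °C
Reagents that add atoms: none
Why: Chemoselective borohydride reduction at −78 °C takes the activated aldehyde well ahead of the methyl ketone, enone and acrylate, and acid-catalysed lactonisation (acyl substitution, C20–O–C7) then closes ring B without touching a stereocentre.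

**Step 9**
Reactants: 15 (5S,6S,11R)-11-(tert-butoxymethyl)-10,10-dimethyl-4-methylidene-5-(4-oxopentyl)-2-oxaspiro[5.5]undec-8-ene-3,7-dione
Product: 16 cis-fused spiro tricycle (5R,8S,9R,10S,13R): (4S,4aR,7R,8aS)-7-acetyl-octahydroisochromen-1-one spiro-linked at C4 to C1 of (6R)-6-(tert-butoxymethyl)-5,5-dimethylcyclohex-3-en-2-one
Conditions: KOt-Bu (20 mol%), THF/t-BuOH 10:1, −40 to 0 °C; pH 7 buffer
Reagents that add atoms: none
Why: In this intramolecular Michael addition (6-endo-trig) ring A has no enolisable hydrogen and only the internal ketone enolate reaches C14 through a chair with the C10 arm equatorial, so C13 equilibrates to the equatorial acetyl epimer (13R, trans to C10) and the lactone enolate is protonated kinetically at C8 on the H9 face (the other face is screened by the axial C1 arm and the axial hydrogens at C11 and C13) to give the cis-fused 8S lactone.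

**Step 10**
Reactants: 16 cis-fused spiro tricycle with C13 acetyl group
Product: 18 C16 enol triflate of 16 (1-substituted vinyl triflate, 5R,8S,9R,10S,13R), via potassium enolate 17 (not isolated)
Conditions: KN(SiMe3)2 (1.0 equiv), THF, −78 °C; PhNTf2, −78 to 0 °C; cold 0.5 M HCl wash
Reagents that add atoms: N-phenylbis(trifluoromethanesulfonimide), O=S(=O)(N(c1ccccc1)S(=O)(=O)C(F)(F)F)C(F)(F)F
Why: Kinetic enolisation and O-triflation takes the unhindered CH3 of the methyl ketone ahead of the tertiary C13–H and C8–H, so no stereocentre is disturbed.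

**Step 11**
Reactants: 18 C16 enol triflate
Product: 19 2-substituted acrylic acid, still the C6 tert-butyl ether and ring A enone (5R,8S,9R,10S,13R)
Conditions: Pd(OAc)2 (5 mol%), PPh3 (10 mol%), CO (1 atm), Et3N, DMF/H2O, 50 °C
Reagents that add atoms: carbon monoxide, [C-]#[O+]; water, O
Why: In this palladium-catalysed hydroxycarbonylation the vinyl triflate adds oxidatively to zerovalent palladium, CO inserts and water cleaves the acyl complex, installing C15 under mild conditions that spare the lactone, enone and ether.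

**Step 12**
Reactants: 19 acrylic acid tert-butyl ether
Product: 21 target CNP0268721.2 (3R,5R,8S,9R,10S,13R), via primary alcohol 20 (not isolated)
Conditions: TFA/CH2Cl2 1:4, 0 to 23 °C
Reagents that add atoms: none
Why: Acidolysis of the tert-butyl ether (E1 loss of isobutene) is followed by an acid-catalysed intramolecular oxa-Michael addition (5-exo-trig, helped by the gem-dimethyl group), in which the C6 oxygen can reach C3 only from its own face, so the C3–O bond closes the 6-oxabicyclo[3.2.1]octanone with 3R and no base touches C8.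

**Compound list**
1 | 4,4-dimethylcyclohex-2-en-1-one | CC1(C)CCC(=O)C=C1 | starting material
2 | 4,4-dimethylcyclohexa-2,5-dien-1-one | CC1(C)C=CC(=O)C=C1 | intermediate
3 | (tert-butoxymethyl)zinc dienolate of 4 | CC(C)(C)OC[Zn]OC1=C[C@H](COC(C)(C)C)C(C)(C)C=C1 | intermediate
4 | (S)-5-(tert-butoxymethyl)-4,4-dimethylcyclohex-2-en-1-one | O=C1C=CC(C)(C)[C@@H](COC(C)(C)C)C1 | intermediate
5 | (5R,6Z)-5-(tert-butoxymethyl)-6-(hydroxymethylidene)-4,4-dimethylcyclohex-2-en-1-one | O=C1C=CC(C)(C)[C@@H](COC(C)(C)C)/C1=C/O | intermediate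
6 | 1-methylcyclopentene | CC1=CCCC1 | starting material
7 | 1-methyl-6,7,8-trioxabicyclo[3.2.1]octane (ozonide, racemic) | CC12CCCC(OO1)O2 | intermediate
8 | 5-oxohexanal | CC(=O)CCCC=O | intermediate
9 | methyl acrylate | C=CC(=O)OC | starting material
10 | methyl 3-hydroxy-2-methylidene-7-oxooctanoate (racemic) | C=C(C(=O)OC)C(O)CCCC(C)=O | intermediate
11 | methyl (Z)-2-(bromomethyl)-7-oxooct-2-enoate | BrC/C(C(=O)OC)=C\CCCC(C)=O | intermediate
12 | methyl (2E)-2-({(E)-[(6R)-6-(tert-butoxymethyl)-5,5-dimethyl-2-oxocyclohex-3-en-1-ylidene]methoxy}methyl)-7-oxooct-2-enoate | O=C1C=CC(C)(C)[C@@H](COC(C)(C)C)/C1=C\OC/C(C(=O)OC)=C\CCCC(C)=O | intermediate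
13 | methyl (3S)-3-[(1S,6R)-6-(tert-butoxymethyl)-1-formyl-5,5-dimethyl-2-oxocyclohex-3-en-1-yl]-2-methylidene-7-oxooctanoate | O=C1C=CC(C)(C)[C@@H](COC(C)(C)C)[C@]1(C=O)[C@H](CCCC(C)=O)C(=C)C(=O)OC | intermediate
14 | methyl (3S)-3-[(1S,6R)-6-(tert-butoxymethyl)-1-(hydroxymethyl)-5,5-dimethyl-2-oxocyclohex-3-en-1-yl]-2-methylidene-7-oxooctanoate | O=C1C=CC(C)(C)[C@@H](COC(C)(C)C)[C@]1(CO)[C@H](CCCC(C)=O)C(=C)C(=O)OC | intermediate
15 | (5S,6S,11R)-11-(tert-butoxymethyl)-10,10-dimethyl-4-methylidene-5-(4-oxopentyl)-2-oxaspiro[5.5]undec-8-ene-3,7-dione | O=C1C=CC(C)(C)[C@@H](COC(C)(C)C)[C@@]12COC(=O)C(=C)[C@H]2CCCC(C)=O | intermediate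
16 | cis-fused spiro tricyclic methyl ketone (5R,8S,9R,10S,13R) | CC(=O)[C@@H]1CC[C@@H]2[C@H](C1)C(=O)OC[C@]21C(=O)C=CC(C)(C)[C@H]1COC(C)(C)C | intermediate
17 | terminal potassium enolate of 16 | [K+].C=C([O-])[C@@H]1CC[C@@H]2[C@H](C1)C(=O)OC[C@]21C(=O)C=CC(C)(C)[C@H]1COC(C)(C)C | intermediate
18 | C16 vinyl triflate (5R,8S,9R,10S,13R) | C=C(OS(=O)(=O)C(F)(F)F)[C@@H]1CC[C@@H]2[C@H](C1)C(=O)OC[C@]21C(=O)C=CC(C)(C)[C@H]1COC(C)(C)C | intermediate
19 | acrylic acid with C6 tert-butyl ether and ring A enone (5R,8S,9R,10S,13R) | C=C(C(=O)O)[C@@H]1CC[C@@H]2[C@H](C1)C(=O)OC[C@]21C(=O)C=CC(C)(C)[C@H]1COC(C)(C)C | intermediate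
20 | acrylic acid with free C6 alcohol and ring A enone (5R,8S,9R,10S,13R) | C=C(C(=O)O)[C@@H]1CC[C@@H]2[C@H](C1)C(=O)OC[C@]21C(=O)C=CC(C)(C)[C@H]1CO | intermediate
21 | CNP0268721.2 (3R,5R,8S,9R,10S,13R) | C=C(C(=O)O)[C@@H]1CC[C@@H]2[C@H](C1)C(=O)OC[C@]21C(=O)C[C@H]2OC[C@@H]1C2(C)C | target

**Total step count:** 12.
**Longest linear sequence:** 9 (steps 1–3 then 7–12, or steps 4–6 then 7–12).

**Three steps most likely to fail**

*Step 2 (the new step).* The α-oxygenated zinc reagent may transfer slowly, or residual salts may erode the ee. The fallback sets out from 2. Stoichiometric lithium bis(tert-butoxymethyl)cuprate, (t-BuOCH2)2CuLi, in THF at −78 °C is a known cuprate hydroxymethyl-anion equivalent. It gives racemic 5-(tert-butoxymethyl)-4,4-dimethylcyclohex-2-en-1-one F1. F1 is resolved by preparative chiral-phase SFC, and the (S)-enantiomer comes back to the route at 4.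

*Step 7.* The enol ether may form as an E/Z mixture, a boat transition state may leak the C9 epimer, or the crowded rearrangement may need temperatures at which the formyl group is lost. The fallback sets out from 11 (with 5 as partner). DABCO in THF/H2O turns the bromide into the allyl ammonium salt 1-[(E)-2-(methoxycarbonyl)-7-oxooct-2-en-1-yl]-1,4-diazabicyclo[2.2.2]octan-1-ium bromide F2. The sodium enolate of 5 then attacks C9 in the known addition–elimination (SN2′) mode of such Baylis–Hillman salts. This forms C9–C10 directly and comes back at 13.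

*Step 9.* Alkoxide may epimerise C8 to the trans-lactone or divert the enolate to acylation at C7. The fallback sets out from 15 and uses a neutral Stork enamine cyclisation. Pyrrolidine with molecular sieves in benzene gives the internal pyrrolidine enamine of 15 F3. Warming closes ring C to the cyclised enamine of 16 F4. Buffered hydrolysis (AcOH/NaOAc/H2O) comes back at 16, with C8 protonated under non-equilibrating conditions.

**Further compounds**
F1 | step 2 | racemic 5-(tert-butoxymethyl)-4,4-dimethylcyclohex-2-en-1-one | O=C1C=CC(C)(C)C(COC(C)(C)C)C1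
F2 | step 7 | 1-[(E)-2-(methoxycarbonyl)-7-oxooct-2-en-1-yl]-1,4-diazabicyclo[2.2.2]octan-1-ium bromide | COC(=O)/C(C[N+]12CCN(CC1)CC2)=C/CCCC(C)=O.[Br-]
F3 | step 9 | internal (E)-pyrrolidine enamine of 15 | O=C1C=CC(C)(C)[C@@H](COC(C)(C)C)[C@@]12COC(=O)C(=C)[C@H]2CC/C=C(\C)N1CCCC1
F4 | step 9 | cyclised pyrrolidine enamine of 16 | C=C(N1CCCC1)[C@@H]1CC[C@@H]2[C@H](C1)C(=O)OC[C@]21C(=O)C=CC(C)(C)[C@H]1COC(C)(C)C
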